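Labdane numbering is used. Ring B (C5–C6–C7–C8–C9–C10) carries the 1,2-pair C7–OAc/C8=C17H2, a reduced α-methylene ketone. The plan rests on removing C8: ring B is traced to a trans-fused cyclopentanone in which C9 is bonded directly to the carbonyl carbon C7. In one operation dibromomethyllithium adds to C7, the β-oxido carbenoid shifts C9 (side chain and configuration intact) onto the new carbon C8, enlarging the five-membered ring to ring B, and the regiodefined C7–C8 enolate is trapped by an iminium salt as the C17 precursor. The hydrindanone comes from an enantioselective allylation–Wacker–aldol sequence, C–H chlorination and one face-selective hydrogenation; the imide is added last by Wittig olefination.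

Key step: step 8

Convention: α is the face opposite to the C10 methyl group; the bicyclic intermediates before step 8 lack C8 and C17, and their ketone carbon is C7.
Assumption: in step 2 the sense of induction is taken by analogy with 2-methylcyclohexanone, where the (S)-ligand gives the (S)-ketone; if this substrate behaves oppositely, the other ligand enantiomer is used.

Step 1
Reactants: 1 2,2,6-trimethylcyclohexan-1-one (racemic); 2 allyl chloroformate
Product: 4 allyl 2,6,6-trimethylcyclohex-1-en-1-yl carbonate, via lithium enolate 3 (not isolated)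
Conditions: LiN(SiMe3)2, THF, 0 °C; then 2, −78 °C → rt
Reagents that add atoms: none
Why: Enolate O-acylation: 1 can enolise only toward C10 because C4 is quaternary, and the chloroformate traps the tetrasubstituted lithium enolate on oxygen, which erases the stereocentre of racemic 1.

Step 2
Reactants: 4 allyl 2,6,6-trimethylcyclohex-1-en-1-yl carbonate
Product: 5 (R)-2-allyl-2,6,6-trimethylcyclohexan-1-one
Conditions: Pd2(dba)3 (cat.), (R)-t-Bu-PHOX (cat.), THF, 25 °C
Reagents that add atoms: none
Why: Decarboxylative asymmetric allylic alkylation (Tsuji allylation): zerovalent palladium ionises the allyl carbonate, CO2 is lost, and the enolate is allylated inside the chiral PHOX–palladium allyl complex, which differentiates the enolate faces and sets the quaternary centre C10 as (R).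

Step 3
Reactants: 5 (R)-2-allyl-2,6,6-trimethylcyclohexan-1-one
Product: 6 (R)-2,2,6-trimethyl-6-(2-oxopropyl)cyclohexan-1-one
Conditions: PdCl2 (cat.), Cu(OAc)2 (cat.), O2 (1 atm), DMA/H2O, rt
Reagents that add atoms: water, O
Why: Tsuji–Wacker oxidation: Markovnikov oxypalladation of the terminal alkene by divalent palladium and β-hydride elimination give the methyl ketone while Cu(OAc)2/O2 re-oxidise the metal; no stereocentre is involved.

Step 4
Reactants: 6 (R)-2,2,6-trimethyl-6-(2-oxopropyl)cyclohexan-1-one
Product: 7 (7aR)-4,4,7a-trimethyl-1,4,5,6,7,7a-hexahydro-2H-inden-2-one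
Conditions: KOH, xylenes, 110 °C, Dean–Stark
Reagents that add atoms: none
Why: Intramolecular aldol condensation: the ring ketone C5 has no α-hydrogen, so only the methyl ketone enolises, its methyl carbon (C6) attacks C5 to close the five-membered ring, and dehydration gives the C5=C6 enone.

Step 5
Reactants: 7 (7aR)-4,4,7a-trimethyl-1,4,5,6,7,7a-hexahydro-2H-inden-2-one
Product: 8 (6S,7aS)-6-chloro-4,4,7a-trimethyl-1,4,5,6,7,7a-hexahydro-2H-inden-2-one (2α-chloro enone)
Conditions: t-BuN(Cl)C(O)Ar (Ar = 3,5-(CF3)2C6H3, 1.1 equiv), Cs2CO3, PhH, visible light, 55 °C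
Reagents that add atoms: N-tert-butyl-N-chloro-3,5-bis(trifluoromethyl)benzamide, CC(C)(C)N(Cl)C(=O)c1cc(cc(c1)C(F)(F)F)C(F)(F)F
Why: Site-selective aliphatic C–H chlorination by an amidyl-radical chain: the bulky electrophilic radical should abstract hydrogen at C2, the only ring CH2 not flanked by a quaternary carbon and the one most remote from the electron-poor enone (which has no allylic C–H), and the C2 radical should take chlorine from the α-face because the axial 4β- and 10β-methyl groups block the β-face, giving the equatorial 2α-chloride.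

Step 6
Reactants: 8 2α-chloro enone; 9 2,2-dimethoxyacetaldehyde
Product: 10 (6S,7aS)-6-chloro-1-(2,2-dimethoxyethylidene)-4,4,7a-trimethyl-1,4,5,6,7,7a-hexahydro-2H-inden-2-one (C9=C11 geometry not defined)
Conditions: KOH, MeOH/H2O (9 as 60% aq. solution), 0 °C → rt
Reagents that add atoms: none
Why: Claisen–Schmidt condensation (crossed aldol, then E1cB dehydration): C9 is the only enolisable position of 8 and the aldehyde cannot enolise, so the exocyclic C9=C11 bond forms without regiochemical choice, and its geometry is irrelevant because step 7 saturates it.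

Step 7
Reactants: 10 cross-conjugated dienone
Product: 11 trans-fused 6-chloro-1-(2,2-dimethoxyethyl)-4,4,7a-trimethyloctahydro-2H-inden-2-one (2α-Cl; H5α; side chain at C9 β; C7 ketone)
Conditions: H2 (3 atm), Pd/C, EtOAc, rt
Reagents that add atoms: none
Why: Heterogeneous hydrogenation should deliver hydrogen to both C=C bonds from the α-face, because the axial 10β- and 4β-methyl groups shield the β-face of the flat dienone, which sets H5α (trans ring fusion) and H9α (side chain β); the acetal and the secondary chloride are inert under neutral conditions.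

Step 8
Reactants: 11 trans-hydrindan-7-one
Product: 15 2α-chloro-17-(dimethylamino)-12,12-dimethoxy-13,14,15,16-tetranorlabdan-7-one (C8 epimers), via lithium alkoxide 12 (not isolated), via β-oxido carbenoid 13 (not isolated), via lithium enolate 14 (not isolated)
Conditions: CH2Br2, LiN(iPr)2, THF, −95 °C; then 11; n-BuLi, −95 → −20 °C; CH2=NMe2+ I−, −78 °C → rt
Reagents that add atoms: dibromomethane, BrCBr; dimethylmethyleneammonium iodide (Eschenmoser's salt), C=[N+](C)C.[I-]
Why: Dibromomethyllithium adds to the C7 carbonyl (α-face, away from the C10 methyl), bromine–lithium exchange gives the β-oxido carbenoid, and the C7–C9 bond shifts to the carbenoid carbon with loss of LiBr, so that this carbon becomes C8 and the lithium enolate C7(OLi)=C8 forms regiospecifically before the iminium salt aminomethylates it at C8. The closest known reaction type is the one-carbon ring enlargement of cycloalkanones through β-oxido carbenoids with electrophilic trapping of the resulting enolate, completed here by a Mannich reaction. No ring is closed by cyclisation: ring B arises from the cyclopentanone by a 1,2-alkyl shift, a five- to six-membered ring expansion. C9 migrates with retention, so its side chain stays β; the carbinol centre C7 is lost on rearrangement and the new C8 centre, formed as a mixture, is erased in step 9. The step needs migration of C9 and not of C6: the more substituted α-carbon is the better migrating group in this carbenoid rearrangement, and the rotamer with bromine anti to C9 also keeps the halogen away from the hindered C9/C10 flank. Enolisation should be limited by adding 11 to preformed LiCHBr2 at −95 °C, and the acetal and the secondary chloride are inert to the organolithium reagents.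

Step 9
Reactants: 15 Mannich base
Product: 17 2α-chloro-12,12-dimethoxy-13,14,15,16-tetranorlabd-8(17)-en-7-one, via ammonium iodide 16 (not isolated)
Conditions: MeI, CH2Cl2, rt; then aq. NaHCO3, rt
Reagents that add atoms: none
Why: Quaternisation of the Mannich base and E1cB (Hofmann-type) elimination of trimethylamine give the exocyclic C8=C17 enone, the weak base avoiding migration of the double bond toward C9.

Step 10
Reactants: 17 exo-methylene ketone
Product: 18 2α-chloro-12,12-dimethoxy-13,14,15,16-tetranorlabd-8(17)-en-7β-ol
Conditions: NaBH4, CeCl3·7H2O, MeOH, −78 °C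
Reagents that add atoms: none
Why: Luche reduction (1,2-selective): axial hydride attack from the α-face, which meets only the axial hydrogens at C5 and C9, should give the equatorial 7β-alcohol.

Step 11
Reactants: 18 7β-allylic alcohol
Product: 19 7β-acetoxy-2α-chloro-12,12-dimethoxy-13,14,15,16-tetranorlabd-8(17)-ene
Conditions: Ac2O, pyridine, DMAP (cat.), CH2Cl2, rt
Reagents that add atoms: acetic anhydride, CC(=O)OC(C)=O
Why: DMAP-catalysed O-acylation of the secondary allylic alcohol, with retention at C7.

Step 12
Reactants: 19 acetate acetal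
Product: 20 7β-acetoxy-2α-chloro-13,14,15,16-tetranorlabd-8(17)-en-12-al
Conditions: TsOH·H2O (cat.), acetone/H2O, rt
Reagents that add atoms: water, O
Why: Acid-catalysed acetal hydrolysis under conditions too mild to ionise the allylic acetate or to engage the exocyclic alkene.

Step 13
Reactants: 20 aldehyde; 21 maleimide
Product: 23 CNP0220384.1, (E)-3-[2-(7β-acetoxy-2α-chloro-8(17)-methylene bicyclic core)ethylidene]pyrrolidine-2,5-dione, via phosphorus ylide 22 (not isolated)
Conditions: PPh3, THF, rt; then 20, 60 °C
Reagents that add atoms: none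
Why: Wittig olefination: conjugate addition of PPh3 to maleimide and proton shift give the stabilised succinimidyl ylide, which should condense with the aldehyde to the (E)-alkylidene succinimide (C11 cis to the ring CH2, trans to the C16 carbonyl).

Compound list
1 | 2,2,6-trimethylcyclohexan-1-one (racemic) | CC1CCCC(C)(C)C1=O | starting material
2 | allyl chloroformate | C=CCOC(=O)Cl | starting material
3 | lithium 2,6,6-trimethylcyclohex-1-en-1-olate | [Li+].[O-]C1=C(C)CCCC1(C)C | intermediate
4 | allyl 2,6,6-trimethylcyclohex-1-en-1-yl carbonate | C=CCOC(=O)OC1=C(C)CCCC1(C)C | intermediate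
5 | (R)-2-allyl-2,6,6-trimethylcyclohexan-1-one | O=C1C(C)(C)CCC[C@]1(C)CC=C | intermediate
6 | (R)-2,2,6-trimethyl-6-(2-oxopropyl)cyclohexan-1-one | O=C1C(C)(C)CCC[C@]1(C)CC(C)=O | intermediate
7 | (7aR)-4,4,7a-trimethyl-1,4,5,6,7,7a-hexahydro-2H-inden-2-one | O=C1C=C2C(C)(C)CCC[C@]2(C)C1 | intermediate
8 | (6S,7aS)-6-chloro-4,4,7a-trimethyl-1,4,5,6,7,7a-hexahydro-2H-inden-2-one | O=C1C=C2C(C)(C)C[C@H](Cl)C[C@]2(C)C1 | intermediate
9 | 2,2-dimethoxyacetaldehyde | COC(OC)C=O | starting material
10 | (6S,7aS)-6-chloro-1-(2,2-dimethoxyethylidene)-4,4,7a-trimethyl-1,4,5,6,7,7a-hexahydro-2H-inden-2-one (alkene geometry not defined) | O=C1C=C2C(C)(C)C[C@H](Cl)C[C@]2(C)C1=CC(OC)OC | intermediate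
11 | trans-fused 6-chloro-1-(2,2-dimethoxyethyl)-4,4,7a-trimethyloctahydro-2H-inden-2-one (2α-Cl, H5α, 9β side chain, 10β-methyl) | O=C1C[C@H]2C(C)(C)C[C@H](Cl)C[C@]2(C)[C@H]1CC(OC)OC | intermediate
12 | lithium alkoxide of the C7 dibromomethyl carbinol from 11 (C7 configuration immaterial) | [Li+].[O-]C1(C(Br)Br)C[C@H]2C(C)(C)C[C@H](Cl)C[C@]2(C)[C@H]1CC(OC)OC | intermediate
13 | β-oxido carbenoid (lithium alkoxide with C7–CH(Li)Br) | [Li+].[O-]C1(C([Li])Br)C[C@H]2C(C)(C)C[C@H](Cl)C[C@]2(C)[C@H]1CC(OC)OC | intermediate
14 | lithium C7–C8 enolate of the ring-enlarged ketone | C1=C([O-])C[C@H]2C(C)(C)C[C@H](Cl)C[C@]2(C)[C@H]1CC(OC)OC.[Li+] | intermediate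
15 | 2α-chloro-17-(dimethylamino)-12,12-dimethoxy-13,14,15,16-tetranorlabdan-7-one (C8 epimers) | CN(C)CC1C(=O)C[C@H]2C(C)(C)C[C@H](Cl)C[C@]2(C)[C@H]1CC(OC)OC | intermediate
16 | trimethylammonium iodide of 15 | C[N+](C)(C)CC1C(=O)C[C@H]2C(C)(C)C[C@H](Cl)C[C@]2(C)[C@H]1CC(OC)OC.[I-] | intermediate
17 | 2α-chloro-12,12-dimethoxy-13,14,15,16-tetranorlabd-8(17)-en-7-one | C=C1C(=O)C[C@H]2C(C)(C)C[C@H](Cl)C[C@]2(C)[C@H]1CC(OC)OC | intermediate
18 | 2α-chloro-12,12-dimethoxy-13,14,15,16-tetranorlabd-8(17)-en-7β-ol | C=C1[C@@H](O)C[C@H]2C(C)(C)C[C@H](Cl)C[C@]2(C)[C@H]1CC(OC)OC | intermediate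
19 | 7β-acetoxy-2α-chloro-12,12-dimethoxy-13,14,15,16-tetranorlabd-8(17)-ene | C=C1[C@@H](OC(C)=O)C[C@H]2C(C)(C)C[C@H](Cl)C[C@]2(C)[C@H]1CC(OC)OC | intermediate
20 | 7β-acetoxy-2α-chloro-13,14,15,16-tetranorlabd-8(17)-en-12-al | C=C1[C@@H](OC(C)=O)C[C@H]2C(C)(C)C[C@H](Cl)C[C@]2(C)[C@H]1CC=O | intermediate
21 | maleimide | O=C1C=CC(=O)N1 | starting material
22 | 3-(triphenylphosphoranylidene)pyrrolidine-2,5-dione | O=C1CC(=P(c2ccccc2)(c2ccccc2)c2ccccc2)C(=O)N1 | intermediate
23 | CNP0220384.1, (12E)-7β-acetoxy-2α-chlorolabda-8(17),12-diene 15,16-imide | C=C1[C@@H](OC(C)=O)C[C@H]2C(C)(C)C[C@H](Cl)C[C@]2(C)[C@H]1C/C=C1\CC(=O)NC1=O | target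

Total step count: 13. Longest linear sequence: 13 steps (1 to 23).

Steps most likely to fail

Step 8. The carbenoid reagent may deprotonate the hindered ketone instead of adding to it, or C6 may migrate in place of C9, which would place the new carbon on the wrong side of the carbonyl. The fallback sets out from 11 and returns at 17. Compound 11 is homologated with TMSCHN2 and AlMe3 (CH2Cl2, −78 → −20 °C). In this diazoalkane ring expansion the less substituted C6 migrates, so the inserted carbon becomes C7 and the old carbonyl carbon becomes C8, which should give the ring-B α-silyl ketone F1. K2CO3/MeOH removes the silyl group to give the 8-ketone F2. Wittig methylenation (Ph3P=CH2, THF) gives the 8(17)-alkene F3. Allylic oxidation with SeO2/t-BuOOH gives the 7α-alcohol F4, and Dess–Martin periodinane oxidises it to enone 17.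

Step 5. Hydrogen abstraction may spread over C1, C2 and C3, chlorine may be transferred to the β-face, or radicals may add to the enone. The fallback sets out from 7 and returns at 8. Quinuclidine-mediated anodic C–H oxidation (Me4N·BF4, HFIP/MeCN, O2, carbon anode) converts the C2 methylene into the 2-ketone F5. NaBH4 (MeOH/CH2Cl2, −78 °C) should reduce the saturated ketone faster than the enone and attack from the α-face, since the β-face is blocked by the two syn-axial methyl groups, giving the axial 2β-alcohol F6. PPh3/CCl4 (Appel reaction) then replaces the hydroxyl with inversion to give the 2α-chloride 8.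

Step 7. Hydrogen may be delivered to the β-face at C5 or C9, the reduction may stall at the hindered C5=C6 bond, or the C–Cl bond may undergo hydrogenolysis. The fallback sets out from 10 and returns at 11. Both enone double bonds are reduced by hydrogen-atom-transfer conjugate reduction (Mn(dpm)3, PhSiH3, i-PrOH), which leaves the C–Cl bond alone and should deliver hydrogen to C5 from the open α-face. Protonation at C9 on work-up may give 11 together with its C9 epimer F7. NaOMe/MeOH equilibrates F7 to 11, whose side chain is pseudo-equatorial and cis to the C10 methyl, as in 17β-substituted 16-oxo steroids.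

Further compounds
F1 | step 8 | 2α-chloro-12,12-dimethoxy-7-(trimethylsilyl)-13,14,15,16,17-pentanorlabdan-8-one (C7 epimers) | O=C1C([Si](C)(C)C)C[C@H]2C(C)(C)C[C@H](Cl)C[C@]2(C)[C@H]1CC(OC)OC
F2 | step 8 | 2α-chloro-12,12-dimethoxy-13,14,15,16,17-pentanorlabdan-8-one | O=C1CC[C@H]2C(C)(C)C[C@H](Cl)C[C@]2(C)[C@H]1CC(OC)OC
F3 | step 8 | 2α-chloro-12,12-dimethoxy-13,14,15,16-tetranorlabd-8(17)-ene | C=C1CC[C@H]2C(C)(C)C[C@H](Cl)C[C@]2(C)[C@H]1CC(OC)OC
F4 | step 8 | 2α-chloro-12,12-dimethoxy-13,14,15,16-tetranorlabd-8(17)-en-7α-ol | C=C1[C@H](O)C[C@H]2C(C)(C)C[C@H](Cl)C[C@]2(C)[C@H]1CC(OC)OC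
F5 | step 5 | 6-oxo derivative of 7 (4,4,7a-trimethyl-4,5,7,7a-tetrahydro-1H-indene-2,6-dione, 10β-methyl) | O=C1C=C2C(C)(C)CC(=O)C[C@]2(C)C1
F6 | step 5 | 6-hydroxy analogue of 8 with axial 2β-OH | O=C1C=C2C(C)(C)C[C@@H](O)C[C@]2(C)C1
F7 | step 7 | C9 epimer of 11 (side chain α) | O=C1C[C@H]2C(C)(C)C[C@H](Cl)C[C@]2(C)[C@@H]1CC(OC)OC
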